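**Plan**

1. Retrosynthesis: the C13=C14 bond (olefination), the C8–O and C9–H bonds (hydration of a C8=C9 alkene) and the C4–C18 and C4–C19 bonds (methylation and carbonylation at a former C4 ketone) are cut first; both rings are then opened together by cutting C5–C10 and C6–C7.
2. Enabling feature: ring B (C5–C10) carries the tertiary carbinol C8 next to the side-chain-bearing C9, so it is a masked cyclohexene with a C8=C9 double bond, the retron of a [4+2] between a C7=C8–C9=C10 diene and a C5–C6 unit. Ring A (C1–C5, C10) is the four-atom tether, and C4, quaternary in the target, is carried as a ketone that activates a C5≡C6 alkyne.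
3. Forward: an acyclic dienyl ynone is assembled from acetylacetone (C8, C9, C10, C17, C20), a bromo ketal (C11–C13, C16), a zinc reagent (C1–C4), CH2Br2 (C7) and ethynylmagnesium bromide (C5, C6). Rings A and B form together in step 7; C19, C18, the 8α-hydroxyl, C14–C15 and the acetate follow.
4. Stereochemistry: C10 from a chiral oxazaborolidinium catalyst in the cycloaddition; C5 (axial protonation, trans fusion) and C4 (equatorial methylation anti to the C10 methyl) in one reductive alkylation; C8 and C9 by syn hydroboration from the α face; 13E from the olefination.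

Key step: step 7

Atom numbers are labdane numbers (C1–C20); α is the face opposite to the C10 methyl group; labdane-based names carry the absolute configuration shown in the SMILES.
The oxazaborolidinium enantiomer in step 7 is the one that gives the (10R) dienone 10.

**Route**

Step 1
Reactants: 1 acetylacetone; 2 2-(2-bromoethyl)-2-methyl-1,3-dioxolane
Product: 3 3-[2-(2-methyl-1,3-dioxolan-2-yl)ethyl]pentane-2,4-dione
Conditions: K2CO3, NaI (cat.), acetone, reflux
Reagents that add atoms: none
Why: C-alkylation of the 1,3-diketone enolate with a primary bromide (activated in situ as the iodide) is a standard acetylacetone alkylation and creates no stereocentre.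

Step 2
Reactants: 3 3-[2-(2-methyl-1,3-dioxolan-2-yl)ethyl]pentane-2,4-dione
Product: 4 (2E)-3-acetyl-5-(2-methyl-1,3-dioxolan-2-yl)pent-2-en-2-yl trifluoromethanesulfonate
Conditions: Tf2O, 1,8-diazabicyclo[5.4.0]undec-7-ene (DBU), CH2Cl2, −78 to 0 °C
Reagents that add atoms: trifluoromethanesulfonic anhydride, O=S(=O)(OS(=O)(=O)C(F)(F)F)C(F)(F)F
Why: Stereoselective enol triflation of a 1,3-dicarbonyl compound: with a non-chelating amidinium counter-ion the open, dipole-minimised enolate should be triflated so that the triflate lies trans to the remaining acetyl group (E), which is the geometry that later places the tether outside the diene.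

Step 3
Reactants: 4 (2E)-3-acetyl-5-(2-methyl-1,3-dioxolan-2-yl)pent-2-en-2-yl trifluoromethanesulfonate; 5 (4-ethoxy-4-oxobutyl)zinc bromide
Product: 6 ethyl (5E)-6-acetyl-5-methyl-8-(2-methyl-1,3-dioxolan-2-yl)oct-5-enoate
Conditions: Pd(PPh3)4 (5 mol %), THF, 25 to 45 °C
Reagents that add atoms: none
Why: Negishi cross-coupling of a functionalised alkylzinc halide with an alkenyl triflate proceeds with retention of alkene geometry and tolerates ketone, ester and ketal.

Step 4
Reactants: 6 ethyl (5E)-6-acetyl-5-methyl-8-(2-methyl-1,3-dioxolan-2-yl)oct-5-enoate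
Product: 7 ethyl (5E)-5-methyl-8-(2-methyl-1,3-dioxolan-2-yl)-6-(prop-1-en-2-yl)oct-5-enoate
Conditions: Zn, CH2Br2, TiCl4, THF/CH2Cl2, 0 °C to rt
Reagents that add atoms: dibromomethane, BrCBr
Why: Takai–Lombardo methylenation is a non-basic olefination that should convert the hindered, enolisable ketone into the 1,1-disubstituted alkene without touching the ester or scrambling the tetrasubstituted double bond.

Step 5
Reactants: 7 ethyl (5E)-5-methyl-8-(2-methyl-1,3-dioxolan-2-yl)-6-(prop-1-en-2-yl)oct-5-enoate
Product: 8 (5E)-N-methoxy-N,5-dimethyl-8-(2-methyl-1,3-dioxolan-2-yl)-6-(prop-1-en-2-yl)oct-5-enamide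
Conditions: MeNH(OMe)·HCl, i-PrMgCl, THF, −20 to 0 °C
Reagents that add atoms: N,O-dimethylhydroxylamine hydrochloride, CNOC.Cl
Why: Direct aminolysis of the unhindered ethyl ester by the chloromagnesium amide of N,O-dimethylhydroxylamine is the standard ester-to-Weinreb-amide conversion.

Step 6
Reactants: 8 (5E)-N-methoxy-N,5-dimethyl-8-(2-methyl-1,3-dioxolan-2-yl)-6-(prop-1-en-2-yl)oct-5-enamide
Product: 9 (7E)-7-methyl-10-(2-methyl-1,3-dioxolan-2-yl)-8-(prop-1-en-2-yl)dec-7-en-1-yn-3-one
Conditions: HC≡CMgBr, THF, 0 °C; inverse quench into cold aq. citric acid; used at once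
Reagents that add atoms: ethynylmagnesium bromide, C#C[Mg]Br
Why: Weinreb ketone synthesis: the chelated tetrahedral adduct prevents over-addition and releases the terminal ynone only on the cold acidic quench, which also protonates the liberated amine and so suppresses its conjugate addition.

Step 7
Reactants: 9 (7E)-7-methyl-10-(2-methyl-1,3-dioxolan-2-yl)-8-(prop-1-en-2-yl)dec-7-en-1-yn-3-one
Product: 10 (10R)-13,13-(ethylenedioxy)-14,15,18,19-tetranorlabda-5,8-dien-4-one
Conditions: 3,3-diphenyl-1-(2-methylphenyl)tetrahydro-1H,3H-pyrrolo[1,2-c][1,3,2]oxazaborole (20 mol %; enantiomer chosen for the 10R configuration), HN(SO2CF3)2 (20 mol %), CH2Cl2, −78 to −40 °C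
Reagents that add atoms: none
Why: Proposed new method: the cationic boron binds the C4 carbonyl of ynone 9 and lowers the LUMO of the conjugated C5≡C6 π bond, and the tethered C7=C8–C9=C10 diene adds in a concerted but asynchronous [4+2] in which the unhindered, most nucleophilic terminus C7 bonds first to the β-carbon C6 and the congested C5–C10 bond closes last. The closest known reaction types are oxazaborolidinium-catalysed intermolecular Diels–Alder reactions of enones and acetylenic carbonyl dienophiles and the thermal or Lewis-acid-promoted type 1 intramolecular Diels–Alder reaction of dienyl ynones; the catalyst-controlled intramolecular version on a tether-ketone ynone that creates a quaternary ring-fusion carbon is the untested part. Ring A (C1–C5 and C10) closes through the C5–C10 bond as the fused six-membered tether ring of a type 1 intramolecular Diels–Alder reaction, and ring B (C5–C10) is the cyclohexa-1,4-diene ring made by the two new σ bonds C6–C7 and C5–C10. C10 is the only stereocentre formed, because the alkyne leaves C5 and C6 sp2 and removes any endo/exo question; its configuration is set by the catalyst, whose aryl groups shield one face of the bound ynone so that only one of the two mirror-image folds of the tether is open. The step needs enantioface selectivity at C10 and a catalysed rate well above the racemic thermal background, which the low temperature and the slow uncatalysed reaction of the hindered diene should secure; regiochemistry is fixed by the four-atom tether, matched by the polarisation of both partners, and made geometrically possible by the E configuration of C9=C10 (tether outside, C20 methyl inside).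

Step 8
Reactants: 10 (10R)-13,13-(ethylenedioxy)-14,15,18,19-tetranorlabda-5,8-dien-4-one
Product: 12 13,13-(ethylenedioxy)-14,15,18,19-tetranorlabda-4,8-dien-4-yl trifluoromethanesulfonate, via lithium enolate 11 (not isolated)
Conditions: Li, t-BuOH (1 equiv), NH3/THF, −78 °C; NH3 removed; PhNTf2, THF, −78 to 0 °C
Reagents that add atoms: N-phenylbis(trifluoromethanesulfonimide), O=S(=O)(N(c1ccccc1)S(=O)(=O)C(F)(F)F)C(F)(F)F
Why: Dissolving-metal 1,4-reduction of the enone gives the C4(O)=C5 lithium enolate regiospecifically, and O-triflation of this enolate (reductive enolate trapping) fixes the double bond at C4=C5; the isolated C8=C9 alkene and the ketal are inert.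

Step 9
Reactants: 12 13,13-(ethylenedioxy)-14,15,18,19-tetranorlabda-4,8-dien-4-yl trifluoromethanesulfonate
Product: 13 methyl 13,13-(ethylenedioxy)-14,15,18-trinorlabda-4,8-dien-19-oate
Conditions: Pd(OAc)2 (5 mol %), Ph2P(CH2)3PPh2, CO (1 atm), Et3N, MeOH/DMF, 60 °C
Reagents that add atoms: carbon monoxide, [C-]#[O+]; methanol, CO
Why: Palladium-catalysed alkoxycarbonylation of an alkenyl triflate (oxidative addition, CO insertion, methanolysis) installs C19 at the ester oxidation level on C4.

Step 10
Reactants: 13 methyl 13,13-(ethylenedioxy)-14,15,18-trinorlabda-4,8-dien-19-oate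
Product: 15 methyl 13,13-(ethylenedioxy)-14,15-dinorlabd-8-en-19-oate, via lithium ester enolate 14 (not isolated)
Conditions: Li, t-BuOH (1 equiv), NH3/THF, −78 °C; isoprene; then MeI, −78 to −33 °C
Reagents that add atoms: iodomethane, CI
Why: Birch-type reductive alkylation of the α,β-unsaturated ester: the β-carbon C5 should be protonated axially to give the trans ring fusion (5α-H), and the resulting C4 ester enolate should be methylated from the equatorial α face, anti to the axial C10 methyl, leaving the ester axial (C19, β).

Step 11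
Reactants: 15 methyl 13,13-(ethylenedioxy)-14,15-dinorlabd-8-en-19-oate
Product: 17 methyl 13,13-(ethylenedioxy)-8α-hydroxy-14,15-dinorlabdan-19-oate, via 8α-alkylborane 16 (not isolated)
Conditions: BH3·THF, THF, 0 °C to rt; then NaOH, H2O2, 0 to 40 °C
Reagents that add atoms: hydrogen peroxide, OO
Why: Hydroboration–oxidation adds H and B syn from the α face (the β face is blocked by the C10 methyl), with boron going to the less hindered C8 and not the neopentyl C9, and oxidation with retention should give 8α-OH and 9α-H together, as in hydroboration of 1,2-dialkylcyclohexenes.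

Step 12
Reactants: 17 methyl 13,13-(ethylenedioxy)-8α-hydroxy-14,15-dinorlabdan-19-oate
Product: 18 methyl 8α-hydroxy-13-oxo-14,15-dinorlabdan-19-oate
Conditions: pyridinium p-toluenesulfonate (cat.), acetone/H2O, 40 °C
Reagents that add atoms: water, O
Why: Mild acid-catalysed ketal hydrolysis frees the methyl ketone while the tertiary alcohol and the hindered ester are left untouched.

Step 13
Reactants: 18 methyl 8α-hydroxy-13-oxo-14,15-dinorlabdan-19-oate
Product: 19 15-ethyl 19-methyl (13E)-8α-hydroxylabd-13-ene-15,19-dioate
Conditions: (EtO)2P(O)CH2CO2Et (slight excess over base), NaH, THF, 0 to 60 °C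
Reagents that add atoms: triethyl phosphonoacetate, CCOC(=O)CP(=O)(OCC)OCC
Why: Horner–Wadsworth–Emmons olefination of the methyl ketone with a stabilised phosphonate carbanion should favour the E enoate (longer chain trans to the ester), the minor Z isomer being removed by chromatography, and keeping the phosphonate in excess avoids the tertiary alkoxide that could add to the enoate.

Step 14
Reactants: 19 15-ethyl 19-methyl (13E)-8α-hydroxylabd-13-ene-15,19-dioate
Product: 20 (13E)-labd-13-ene-8α,15,19-triol
Conditions: i-Bu2AlH (excess), toluene/CH2Cl2, −78 °C to rt; aq. potassium sodium tartrate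
Reagents that add atoms: none
Why: Hydride reduction of both esters (1,2-reduction of the enoate to the allylic alcohol at low temperature, the hindered C19 ester on warming) touches no stereocentre.

Step 15
Reactants: 20 (13E)-labd-13-ene-8α,15,19-triol
Product: 21 (13E)-8α-hydroxylabd-13-ene-15,19-diyl diacetate
Conditions: Ac2O, pyridine, 0 °C to rt
Reagents that add atoms: acetic anhydride, CC(=O)OC(C)=O
Why: Acetylation with Ac2O/pyridine esterifies the two primary hydroxyl groups, while the tertiary 8α-hydroxyl is inert without an acyl-transfer catalyst.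

Step 16
Reactants: 21 (13E)-8α-hydroxylabd-13-ene-15,19-diyl diacetate
Product: 22 (13E)-8α,15-dihydroxylabd-13-en-19-yl acetate
Conditions: K2CO3 (0.2 equiv), MeOH, 0 °C, stopped at mono-deacetylation
Reagents that add atoms: none
Why: Base-catalysed transesterification (Zemplén-type methanolysis) should cleave the unhindered allylic C15 acetate first, while the neopentyl axial C19 acetate (1,3-diaxial to the C10 methyl) survives; any over-cleaved triol 20 is returned to step 15.

**Compound list**

1 | acetylacetone (pentane-2,4-dione) | CC(=O)CC(C)=O | starting material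
2 | 2-(2-bromoethyl)-2-methyl-1,3-dioxolane | CC1(CCBr)OCCO1 | starting material
3 | 3-[2-(2-methyl-1,3-dioxolan-2-yl)ethyl]pentane-2,4-dione | CC(=O)C(CCC1(C)OCCO1)C(C)=O | intermediate
4 | (2E)-3-acetyl-5-(2-methyl-1,3-dioxolan-2-yl)pent-2-en-2-yl trifluoromethanesulfonate | C/C(OS(=O)(=O)C(F)(F)F)=C(/CCC1(C)OCCO1)C(C)=O | intermediate
5 | (4-ethoxy-4-oxobutyl)zinc bromide | CCOC(=O)CCC[Zn]Br | starting material
6 | ethyl (5E)-6-acetyl-5-methyl-8-(2-methyl-1,3-dioxolan-2-yl)oct-5-enoate | CCOC(=O)CCC/C(C)=C(\CCC1(C)OCCO1)C(C)=O | intermediate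
7 | ethyl (5E)-5-methyl-8-(2-methyl-1,3-dioxolan-2-yl)-6-(prop-1-en-2-yl)oct-5-enoate | CCOC(=O)CCC/C(C)=C(\CCC1(C)OCCO1)C(C)=C | intermediate
8 | (5E)-N-methoxy-N,5-dimethyl-8-(2-methyl-1,3-dioxolan-2-yl)-6-(prop-1-en-2-yl)oct-5-enamide | CON(C)C(=O)CCC/C(C)=C(\CCC1(C)OCCO1)C(C)=C | intermediate
9 | (7E)-7-methyl-10-(2-methyl-1,3-dioxolan-2-yl)-8-(prop-1-en-2-yl)dec-7-en-1-yn-3-one | C#CC(=O)CCC/C(C)=C(\CCC1(C)OCCO1)C(C)=C | intermediate
10 | (10R)-13,13-(ethylenedioxy)-14,15,18,19-tetranorlabda-5,8-dien-4-one (ring A ketone at C4; C5=C6 and C8=C9; 10β-methyl) | O=C1CCC[C@]2(C)C(CCC3(C)OCCO3)=C(C)CC=C12 | intermediate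
11 | lithium 13,13-(ethylenedioxy)-14,15,18,19-tetranorlabda-4,8-dien-4-olate (not isolated) | [Li]OC1CCC[C@]2(C)C(CCC3(C)OCCO3)=C(C)CCC=12 | intermediate
12 | 13,13-(ethylenedioxy)-14,15,18,19-tetranorlabda-4,8-dien-4-yl trifluoromethanesulfonate | FC(F)(F)S(=O)(=O)OC1CCC[C@]2(C)C(CCC3(C)OCCO3)=C(C)CCC=12 | intermediate
13 | methyl 13,13-(ethylenedioxy)-14,15,18-trinorlabda-4,8-dien-19-oate | COC(=O)C1CCC[C@]2(C)C(CCC3(C)OCCO3)=C(C)CCC=12 | intermediate
14 | lithium ester enolate of methyl 13,13-(ethylenedioxy)-14,15,18-trinorlabd-8-en-19-oate, 5α-H (not isolated) | COC(O[Li])=C1CCC[C@]2(C)C(CCC3(C)OCCO3)=C(C)CC[C@@H]12 | intermediate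
15 | methyl 13,13-(ethylenedioxy)-14,15-dinorlabd-8-en-19-oate | COC(=O)[C@@]1(C)CCC[C@]2(C)C(CCC3(C)OCCO3)=C(C)CC[C@@H]12 | intermediate
16 | methyl 8α-boranyl-13,13-(ethylenedioxy)-14,15-dinorlabdan-19-oate (not isolated) | COC(=O)[C@@]1(C)CCC[C@]2(C)[C@@H](CCC3(C)OCCO3)[C@](C)(B)CC[C@@H]12 | intermediate
17 | methyl 13,13-(ethylenedioxy)-8α-hydroxy-14,15-dinorlabdan-19-oate | COC(=O)[C@@]1(C)CCC[C@]2(C)[C@@H](CCC3(C)OCCO3)[C@](C)(O)CC[C@@H]12 | intermediate
18 | methyl 8α-hydroxy-13-oxo-14,15-dinorlabdan-19-oate | COC(=O)[C@@]1(C)CCC[C@]2(C)[C@@H](CCC(C)=O)[C@](C)(O)CC[C@@H]12 | intermediate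
19 | 15-ethyl 19-methyl (13E)-8α-hydroxylabd-13-ene-15,19-dioate | COC(=O)[C@@]1(C)CCC[C@]2(C)[C@@H](CC/C(C)=C/C(=O)OCC)[C@](C)(O)CC[C@@H]12 | intermediate
20 | (13E)-labd-13-ene-8α,15,19-triol | OC[C@@]1(C)CCC[C@]2(C)[C@@H](CC/C(C)=C/CO)[C@](C)(O)CC[C@@H]12 | intermediate
21 | (13E)-8α-hydroxylabd-13-ene-15,19-diyl diacetate | CC(=O)OC[C@@]1(C)CCC[C@]2(C)[C@@H](CC/C(C)=C/COC(C)=O)[C@](C)(O)CC[C@@H]12 | intermediate
22 | (13E)-8α,15-dihydroxylabd-13-en-19-yl acetate | CC(=O)OC[C@@]1(C)CCC[C@]2(C)[C@@H](CC/C(C)=C/CO)[C@](C)(O)CC[C@@H]12 | target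

**Step count and risks**

Total steps: 16. Longest linear sequence: 16 steps (1 to 22; compounds 2 and 5 are bought and enter directly).

Steps most likely to fail:

Step 7 (labelled). The Lewis-basic dioxolane may sequester the boron catalyst, the electron-rich diene may be protonated or oligomerised by the strong acid, and the enantiofacial discrimination of the two tether folds may be poor. The fallback uses known chemistry and sets out from 9. Heating 9 in toluene (about 90 °C) should give the thermal type 1 intramolecular Diels–Alder adduct as the racemic dienone F1. Corey–Bakshi–Shibata reduction of F1 with BH3·SMe2 and (S)-1-methyl-3,3-diphenyltetrahydro-1H,3H-pyrrolo[1,2-c][1,3,2]oxazaborole should deliver hydride to the same carbonyl face of both enantiomers. The result is two diastereomeric allylic alcohols, the (4R,10R)-alcohol F2 and the (4R,10S)-alcohol F3, which are separable by chromatography. Oxidation of F2 with MnO2 returns to the route at enantioenriched 10.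

Step 2. Geometric control may be lost through a chelated enolate or through base-mediated isomerisation of the triflate, which would place the tether inside the diene and block the cycloaddition. The fallback sets out from 2 and builds the tetrasubstituted alkene by a stereospecific syn-carbometalation. Alkylation of lithium acetylide–ethylenediamine with 2 in DMSO gives the alkyne F4. Deprotonation with n-BuLi and acylation with ClCO2Et gives the ynoate F5. Syn-carbocupration with isopropenylmagnesium bromide and CuBr·SMe2 at −78 °C, then trapping of the α-cuprio ester with MeI, gives the dienoate F6 with the new methyl cis to the isopropenyl group. Reduction with i-Bu2AlH gives the dienol F7, and PBr3 with pyridine gives the allylic bromide F8. Coupling of F8 with (3-ethoxy-3-oxopropyl)zinc bromide at the primary carbon under zerovalent palladium catalysis (Pd(PPh3)4) returns to the route at 7.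

Step 11. Hydroboration of the hindered tetrasubstituted alkene may be slow, boron may go to C9, or the tertiary alkylborane may isomerise on warming. The fallback sets out from 15 and replaces hydroboration by an acid-mediated ring closure of the kind used for γ,δ-unsaturated ketones. Hydrolysis of the ketal (aq. HCl, THF) gives the keto alkene F9. p-Toluenesulfonic acid in toluene should protonate C9 from the α face and let the enol oxygen capture the C8 cation equatorially, giving the cyclic enol ether F10. Dilute aqueous H2SO4 in THF then opens the enol ether and returns to the route at the hydroxy ketone 18.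

Further compounds
F1 | step 7 | racemic 13,13-(ethylenedioxy)-14,15,18,19-tetranorlabda-5,8-dien-4-one | O=C1CCCC2(C)C(CCC3(C)OCCO3)=C(C)CC=C12
F2 | step 7 | (4R,10R)-13,13-(ethylenedioxy)-14,15,18,19-tetranorlabda-5,8-dien-4-ol | O[C@@H]1CCC[C@]2(C)C(CCC3(C)OCCO3)=C(C)CC=C12
F3 | step 7 | (4R,10S)-13,13-(ethylenedioxy)-14,15,18,19-tetranorlabda-5,8-dien-4-ol | O[C@@H]1CCC[C@@]2(C)C(CCC3(C)OCCO3)=C(C)CC=C12
F4 | step 2 | 2-(but-3-yn-1-yl)-2-methyl-1,3-dioxolane | C#CCCC1(C)OCCO1
F5 | step 2 | ethyl 5-(2-methyl-1,3-dioxolan-2-yl)pent-2-ynoate | CCOC(=O)C#CCCC1(C)OCCO1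
F6 | step 2 | ethyl (2E)-2-methyl-5-(2-methyl-1,3-dioxolan-2-yl)-3-(prop-1-en-2-yl)pent-2-enoate | CCOC(=O)/C(C)=C(\CCC1(C)OCCO1)C(C)=C
F7 | step 2 | (2E)-2-methyl-5-(2-methyl-1,3-dioxolan-2-yl)-3-(prop-1-en-2-yl)pent-2-en-1-ol | OC/C(C)=C(\CCC1(C)OCCO1)C(C)=C
F8 | step 2 | 2-[(3E)-5-bromo-4-methyl-3-(prop-1-en-2-yl)pent-3-en-1-yl]-2-methyl-1,3-dioxolane | BrC/C(C)=C(\CCC1(C)OCCO1)C(C)=C
F9 | step 11 | methyl 13-oxo-14,15-dinorlabd-8-en-19-oate | COC(=O)[C@@]1(C)CCC[C@]2(C)C(CCC(C)=O)=C(C)CC[C@@H]12
F10 | step 11 | methyl 8α,13-epoxy-14,15-dinorlabd-12-en-19-oate | COC(=O)[C@@]1(C)CCC[C@]2(C)[C@H]3CC=C(C)O[C@]3(C)CC[C@@H]12
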